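Ring B is read as a disguised catechol acetonide: O1, the gem-dimethyl carbon C2 and the hydroxyl on C8 (next to C8a) are the O–C(CH3)2–O unit of a 2,2-dimethyl-1,3-benzodioxole. The whole route rests on breaking the pyran ring at C2–C3. In the key step a silyl triflate opens the ketal to an aryloxocarbenium ion, the terminal carbon of an ortho vinyl group attacks the former ketal carbon, and triethylsilane reduces the benzylic C4 cation. One operation closes the chroman, creates quaternary C2 and frees the C8 phenol. The precursor is a 4-vinyl-5-prenyl-6-allyl catechol acetonide; ring A is then attached by B-alkyl Suzuki coupling.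

Key step: step 6

Remark: compounds 1 and 10 are taken as commercial; the target has no stereocentre, so no stereocontrol is needed. Chroman numbering is O1, C2, C3, C4, C4a, C5–C8, C8a.

Step 1
Reactants: 1 5-bromo-2,2-dimethyl-1,3-benzodioxole
Product: 3 5-bromo-2,2-dimethyl-1,3-benzodioxole-4-carbaldehyde, via aryllithium 2 (not isolated)
Conditions: LDA (1.1 equiv), THF, −78 °C; DMF, −78 → 0 °C; aq. NH4Cl
Reagents that add atoms: N,N-dimethylformamide, CN(C)C=O
Why: Directed ortho-lithiation followed by formylation: the C4–H flanked by the dioxole oxygen and the bromine is the most acidic ring proton, and the amide base should deprotonate it at −78 °C without bromine–lithium exchange.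

Step 2
Reactants: 3 5-bromo-2,2-dimethyl-1,3-benzodioxole-4-carbaldehyde
Product: 4 5-bromo-6-iodo-2,2-dimethyl-1,3-benzodioxole-4-carbaldehyde
Conditions: NIS (1.2 equiv), TFA (0.5 equiv), MeCN, rt → 40 °C, dark
Reagents that add atoms: N-iodosuccinimide, O=C1CCC(=O)N1I
Why: Electrophilic aromatic iodination should go to C6, which is para to a ring oxygen, ortho to bromine and only meta to the formyl group, whereas the other free position C7 is para to the deactivating aldehyde.

Step 3
Reactants: 4 5-bromo-6-iodo-2,2-dimethyl-1,3-benzodioxole-4-carbaldehyde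
Product: 5 5-bromo-4-ethenyl-6-iodo-2,2-dimethyl-1,3-benzodioxole
Conditions: Ph3PCH3Br (1.3 equiv), KOtBu (1.25 equiv), THF, 0 °C → rt
Reagents that add atoms: methyltriphenylphosphonium bromide, C[P+](c1ccccc1)(c1ccccc1)c1ccccc1.[Br-]
Why: Wittig methylenation of a non-enolisable aryl aldehyde; the aryl halides and the ketal are inert to the ylide.

Step 4
Reactants: 5 5-bromo-4-ethenyl-6-iodo-2,2-dimethyl-1,3-benzodioxole
Product: 6 5-bromo-4-ethenyl-2,2-dimethyl-6-(prop-2-en-1-yl)-1,3-benzodioxole
Conditions: allyl-Bpin (1.1 equiv), PdCl2(dppf) (3 mol%), CsF (3 equiv), THF, 60 °C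
Reagents that add atoms: allylboronic acid pinacol ester, C=CCB1OC(C)(C)C(C)(C)O1
Why: Chemoselective Suzuki–Miyaura allylation: oxidative addition to the carbon–iodine bond is far faster than to the carbon–bromine bond, which is also flanked by two ortho substituents, and the unsubstituted allyl group raises no α/γ question.

Step 5
Reactants: 6 5-bromo-4-ethenyl-2,2-dimethyl-6-(prop-2-en-1-yl)-1,3-benzodioxole
Product: 7 4-ethenyl-2,2-dimethyl-5-(3-methylbut-2-en-1-yl)-6-(prop-2-en-1-yl)-1,3-benzodioxole
Conditions: prenylzinc bromide (1.5 equiv), Pd(OAc)2 (2 mol%), CPhos (4 mol%), THF, rt → 40 °C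
Reagents that add atoms: (3-methylbut-2-en-1-yl)zinc bromide, CC(C)=CC[Zn]Br
Why: Negishi coupling of a 3,3-disubstituted allylzinc halide under CPhos ligation is a linear-selective prenylation, because the allylpalladium intermediate settles at its primary terminus before reductive elimination, and the two ortho substituents reinforce that preference.

Step 6
Reactants: 7 4-ethenyl-2,2-dimethyl-5-(3-methylbut-2-en-1-yl)-6-(prop-2-en-1-yl)-1,3-benzodioxole
Product: 9 2,2-dimethyl-5-(3-methylbut-2-en-1-yl)-6-(prop-2-en-1-yl)-3,4-dihydro-2H-chromen-8-ol, via chromanyl triethylsilyl ether 8 (not isolated)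
Conditions: Et3SiH (5 equiv), TESOTf (0.3 equiv), 2,6-di-tert-butyl-4-methylpyridine (0.1 equiv), CH2Cl2 (0.02 M), −78 → −20 °C; then TBAF, THF, 0 °C; aq. NH4Cl
Reagents that add atoms: none
Why: Proposed new method: Et3SiOTf silylates the less hindered ketal oxygen (the one that becomes the C8 hydroxyl) and ionises its bond to the ketal carbon, so the aryloxocarbenium ion sits on the oxygen ortho to the vinyl group; the terminal vinyl carbon then bonds to the ketal carbon (Prins-type addition, formally a 6π electrocyclisation of the 1-oxatrienyl cation), the oxygen-stabilised benzylic C4 cation takes hydride from Et3SiH with regeneration of Et3SiOTf, and fluoride cleaves silyl ether 8 to phenol 9. The closest known reaction types are the opening of 1,3-benzodioxoles at the acetal carbon by carbon nucleophiles (Grignard and organoaluminium reagents) and silane-terminated cyclisations of ketal-derived oxocarbenium ions onto alkenes; a catechol ketal as oxocarbenium source toward a styrene has not been shown. The pyran ring closes in a 6-endo-trig mode with respect to the vinyl group, the only mode that leaves a benzylic, oxygen-stabilised cation. No stereocentre is formed. The step needs regioselective ketal opening, cyclisation ahead of hydride capture, and survival of the prenyl and allyl alkenes: the ion on the wrong oxygen has no partner and recloses, the conjugated ortho vinyl group reacts intramolecularly whereas the weakly nucleophilic silane must react bimolecularly, and the aprotic, buffered, cold medium should leave the isolated alkenes untouched. The C4 cation is held coplanar with the arene by the new ring, so its empty orbital cannot reach the neighbouring prenyl alkene.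

Step 7
Reactants: 10 4,6-dibromobenzene-1,3-diol
Product: 11 1,5-dibromo-2,4-bis(methoxymethoxy)benzene
Conditions: MOMCl (2.5 equiv), i-Pr2NEt (3 equiv), CH2Cl2, 0 °C → rt
Reagents that add atoms: chloromethyl methyl ether, COCCl
Why: Base-mediated O-alkylation of both phenols (MOM ether formation) on a symmetrical substrate, so no selectivity question arises.

Step 8
Reactants: 11 1,5-dibromo-2,4-bis(methoxymethoxy)benzene (2.5 equiv, excess recovered)
Product: 12 1-bromo-2,4-bis(methoxymethoxy)-5-(2-methylbut-3-en-2-yl)benzene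
Conditions: prenyl-Bpin (1.0 equiv), Pd(OAc)2 (3 mol%), JackiePhos (6 mol%), K3PO4 (aq.), MeCN, 70 °C
Reagents that add atoms: 4,4,5,5-tetramethyl-2-(3-methylbut-2-en-1-yl)-1,3,2-dioxaborolane, CC(C)=CCB1OC(C)(C)C(C)(C)O1
Why: Ligand-controlled γ-selective Suzuki–Miyaura coupling of a 3,3-disubstituted allylboronate: SE2′ transmetalation places palladium on the tertiary carbon and an electron-poor biarylphosphine should make reductive elimination faster than isomerisation to the primary allyl, giving the 1,1-dimethylallyl arene, while the excess of the symmetrical dibromide favours mono-coupling.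

Step 9
Reactants: 9 2,2-dimethyl-5-(3-methylbut-2-en-1-yl)-6-(prop-2-en-1-yl)-3,4-dihydro-2H-chromen-8-ol; 12 1-bromo-2,4-bis(methoxymethoxy)-5-(2-methylbut-3-en-2-yl)benzene
Product: 14 6-{3-[2,4-bis(methoxymethoxy)-5-(2-methylbut-3-en-2-yl)phenyl]propyl}-2,2-dimethyl-5-(3-methylbut-2-en-1-yl)-3,4-dihydro-2H-chromen-8-ol, via bis(9-BBN) adduct 13 (not isolated)
Conditions: 9-BBN (2.2 equiv), THF, 0 °C → rt; then K3PO4 (3 M aq.), 12, Pd(OAc)2 (5 mol%), SPhos (10 mol%), THF, 65 °C
Reagents that add atoms: none
Why: Anti-Markovnikov hydroboration with 9-BBN is selective for the monosubstituted allyl group over the trisubstituted prenyl alkene (the phenol is O-borylated and freed again by the aqueous base), and the B-alkyl Suzuki–Miyaura coupling then joins the primary alkylborane to the electron-rich aryl bromide.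

Step 10
Reactants: 14 6-{3-[2,4-bis(methoxymethoxy)-5-(2-methylbut-3-en-2-yl)phenyl]propyl}-2,2-dimethyl-5-(3-methylbut-2-en-1-yl)-3,4-dihydro-2H-chromen-8-ol
Product: 15 kazinol D
Conditions: HCl (3 M aq.), MeOH, rt → 40 °C
Reagents that add atoms: none
Why: Acid-catalysed transacetalisation of the two aryl MOM ethers to methanol; under dilute acid the monosubstituted alkene of the 1,1-dimethylallyl group and the prenyl alkene, which has no ortho hydroxyl, should not be protonated.

Compound list
1 | 5-bromo-2,2-dimethyl-1,3-benzodioxole | CC1(C)Oc2cc(Br)ccc2O1 | starting material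
2 | (5-bromo-2,2-dimethyl-1,3-benzodioxol-4-yl)lithium | CC1(C)Oc2c([Li])c(Br)ccc2O1 | intermediate
3 | 5-bromo-2,2-dimethyl-1,3-benzodioxole-4-carbaldehyde | CC1(C)Oc2c(C=O)c(Br)ccc2O1 | intermediate
4 | 5-bromo-6-iodo-2,2-dimethyl-1,3-benzodioxole-4-carbaldehyde | CC1(C)Oc2c(C=O)c(Br)c(I)cc2O1 | intermediate
5 | 5-bromo-4-ethenyl-6-iodo-2,2-dimethyl-1,3-benzodioxole | CC1(C)Oc2c(C=C)c(Br)c(I)cc2O1 | intermediate
6 | 5-bromo-4-ethenyl-2,2-dimethyl-6-(prop-2-en-1-yl)-1,3-benzodioxole | CC1(C)Oc2c(C=C)c(Br)c(CC=C)cc2O1 | intermediate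
7 | 4-ethenyl-2,2-dimethyl-5-(3-methylbut-2-en-1-yl)-6-(prop-2-en-1-yl)-1,3-benzodioxole | CC1(C)Oc2c(C=C)c(CC=C(C)C)c(CC=C)cc2O1 | intermediate
8 | triethyl{[2,2-dimethyl-5-(3-methylbut-2-en-1-yl)-6-(prop-2-en-1-yl)-3,4-dihydro-2H-chromen-8-yl]oxy}silane | CC[Si](CC)(CC)Oc1cc(CC=C)c(CC=C(C)C)c2CCC(C)(C)Oc12 | intermediate
9 | 2,2-dimethyl-5-(3-methylbut-2-en-1-yl)-6-(prop-2-en-1-yl)-3,4-dihydro-2H-chromen-8-ol | Oc1cc(CC=C)c(CC=C(C)C)c2CCC(C)(C)Oc12 | intermediate
10 | 4,6-dibromobenzene-1,3-diol | Oc1cc(O)c(Br)cc1Br | starting material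
11 | 1,5-dibromo-2,4-bis(methoxymethoxy)benzene | COCOc1cc(OCOC)c(Br)cc1Br | intermediate
12 | 1-bromo-2,4-bis(methoxymethoxy)-5-(2-methylbut-3-en-2-yl)benzene | COCOc1cc(OCOC)c(C(C)(C)C=C)cc1Br | intermediate
13 | 9-{3-[8-(9-borabicyclo[3.3.1]nonan-9-yloxy)-2,2-dimethyl-5-(3-methylbut-2-en-1-yl)-3,4-dihydro-2H-chromen-6-yl]propyl}-9-borabicyclo[3.3.1]nonane | CC(C)=CCc1c(CCCB2C3CCCC2CCC3)cc(OB2C3CCCC2CCC3)c2OC(C)(C)CCc12 | intermediate
14 | 6-{3-[2,4-bis(methoxymethoxy)-5-(2-methylbut-3-en-2-yl)phenyl]propyl}-2,2-dimethyl-5-(3-methylbut-2-en-1-yl)-3,4-dihydro-2H-chromen-8-ol | C=CC(C)(C)c1cc(CCCc2cc(O)c3OC(C)(C)CCc3c2CC=C(C)C)c(OCOC)cc1OCOC | intermediate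
15 | kazinol D | C=CC(C)(C)c1cc(CCCc2cc(O)c3c(c2CC=C(C)C)CCC(C)(C)O3)c(O)cc1O | target

Total step count: 10
Longest linear sequence: 8 steps (steps 1–6, 9 and 10, from compound 1)

Steps most likely to fail

Step 6. The ring-opened oxocarbenium ion may take hydride before it cyclises (plain reductive ketal cleavage to isopropyl ethers), the cyclised cation may lose a proton to a 2H-chromene, or the prenyl alkene may be degraded by cationic chemistry. The fallback sets out from 4 and comes back at 9; it closes the same C2–C3 bond by a known radical cyclisation. The ketal of 4 is hydrolysed while no alkene is present (TFA/H2O, rt) to 6-bromo-2,3-dihydroxy-5-iodobenzaldehyde F1. Its dianion (NaH, DMSO) is alkylated by MOMCl at the non-chelated 3-oxygen to give 6-bromo-2-hydroxy-5-iodo-3-(methoxymethoxy)benzaldehyde F2. Wittig methylenation with excess Ph3P=CH2 gives 3-bromo-2-ethenyl-4-iodo-6-(methoxymethoxy)phenol F3. Alkylation with 2-bromo-2-methylpropanoic acid (NaOH, 2-butanone, 50 °C) gives 2-[3-bromo-2-ethenyl-4-iodo-6-(methoxymethoxy)phenoxy]-2-methylpropanoic acid F4. Photoredox decarboxylation (4CzIPN, arenethiol co-catalyst, K2HPO4, DMF, blue light) generates the tertiary α-aryloxy radical, which adds 6-endo to the vinyl group; hydrogen-atom transfer to the benzylic radical gives 5-bromo-6-iodo-8-(methoxymethoxy)-2,2-dimethyl-3,4-dihydro-2H-chromene F5. Allylation at the iodide as in step 4 gives 5-bromo-8-(methoxymethoxy)-2,2-dimethyl-6-(prop-2-en-1-yl)-3,4-dihydro-2H-chromene F6, and prenylation at the bromide as in step 5 gives 8-(methoxymethoxy)-2,2-dimethyl-5-(3-methylbut-2-en-1-yl)-6-(prop-2-en-1-yl)-3,4-dihydro-2H-chromene F7. Mild acid cleavage of the MOM ether (HCl, MeOH, rt) returns 9.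

Step 8. The tertiary allylpalladium intermediate may isomerise to the primary one before reductive elimination (linear prenyl product), coupling next to the ortho MOM ether may be slow, or the dibromide may couple twice. The fallback sets out from 11 and comes back at 12. Palladium-catalysed α-arylation of isobutyronitrile with excess 11 (NaHMDS, Pd(OAc)2, BINAP, toluene, 80 °C) builds the quaternary carbon as 2-[5-bromo-2,4-bis(methoxymethoxy)phenyl]-2-methylpropanenitrile F8. DIBAL-H (toluene, −78 °C, aqueous work-up) gives 2-[5-bromo-2,4-bis(methoxymethoxy)phenyl]-2-methylpropanal F9, and Wittig methylenation (Ph3P=CH2, THF) gives 12.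

Step 5. Oxidative addition and transmetalation at the bromide flanked by vinyl and allyl may be slow, leading to protodebromination or Heck-type oligomerisation of the styrene. The fallback sets out from 4 and comes back at 7; it couples while the formyl group still activates the bromide and makes the styrene last. Stille allylation of 4 at the iodide (allyltributylstannane, Pd(PPh3)4, toluene, 80 °C) gives 5-bromo-2,2-dimethyl-6-(prop-2-en-1-yl)-1,3-benzodioxole-4-carbaldehyde F10. Stille prenylation of the bromide (tributyl(3-methylbut-2-en-1-yl)stannane, Pd(PPh3)4, CuI, CsF, DMF, 60 °C) gives 2,2-dimethyl-5-(3-methylbut-2-en-1-yl)-6-(prop-2-en-1-yl)-1,3-benzodioxole-4-carbaldehyde F11, and Wittig methylenation as in step 3 gives 7.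

Further compounds
F1 | step 6 | 6-bromo-2,3-dihydroxy-5-iodobenzaldehyde | O=Cc1c(Br)c(I)cc(O)c1O
F2 | step 6 | 6-bromo-2-hydroxy-5-iodo-3-(methoxymethoxy)benzaldehyde | O=Cc1c(Br)c(I)cc(OCOC)c1O
F3 | step 6 | 3-bromo-2-ethenyl-4-iodo-6-(methoxymethoxy)phenol | C=Cc1c(Br)c(I)cc(OCOC)c1O
F4 | step 6 | 2-[3-bromo-2-ethenyl-4-iodo-6-(methoxymethoxy)phenoxy]-2-methylpropanoic acid | C=Cc1c(Br)c(I)cc(OCOC)c1OC(C)(C)C(=O)O
F5 | step 6 | 5-bromo-6-iodo-8-(methoxymethoxy)-2,2-dimethyl-3,4-dihydro-2H-chromene | CC1(C)CCc2c(Br)c(I)cc(OCOC)c2O1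
F6 | step 6 | 5-bromo-8-(methoxymethoxy)-2,2-dimethyl-6-(prop-2-en-1-yl)-3,4-dihydro-2H-chromene | CC1(C)CCc2c(Br)c(CC=C)cc(OCOC)c2O1
F7 | step 6 | 8-(methoxymethoxy)-2,2-dimethyl-5-(3-methylbut-2-en-1-yl)-6-(prop-2-en-1-yl)-3,4-dihydro-2H-chromene | CC1(C)CCc2c(CC=C(C)C)c(CC=C)cc(OCOC)c2O1
F8 | step 8 | 2-[5-bromo-2,4-bis(methoxymethoxy)phenyl]-2-methylpropanenitrile | COCOc1cc(OCOC)c(C(C)(C)C#N)cc1Br
F9 | step 8 | 2-[5-bromo-2,4-bis(methoxymethoxy)phenyl]-2-methylpropanal | COCOc1cc(OCOC)c(C(C)(C)C=O)cc1Br
F10 | step 5 | 5-bromo-2,2-dimethyl-6-(prop-2-en-1-yl)-1,3-benzodioxole-4-carbaldehyde | CC1(C)Oc2c(C=O)c(Br)c(CC=C)cc2O1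
F11 | step 5 | 2,2-dimethyl-5-(3-methylbut-2-en-1-yl)-6-(prop-2-en-1-yl)-1,3-benzodioxole-4-carbaldehyde | CC1(C)Oc2c(C=O)c(CC=C(C)C)c(CC=C)cc2O1
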